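C1 carries the guaiacyl ring C, C2 the CH2OH, C3 the CHO, and C4 is the vinylic CH. Ring A is the dimethoxybenzene (C4a–C8a) and ring B the dihydro ring.
Enabling feature: C1 is benzylic to rings A and C and lies para to the free OH of ring C, so a C1H2 precursor can be oxidized to a para-quinone methide. C2, with its CH2OH drawn as CHO, is an enamine-forming α-carbon held next to C1 by C3=C4–C4a=C8a.
Retrosynthetic cuts, in order: redox change at the C2 and C3 arms, then C1–C2 (opens ring B), then C1–C8a (Negishi), then C3=C4 (Stobbe).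
Forward: a Stobbe condensation joins ring A to the four-carbon chain as the (E)-alkene and a Negishi coupling adds the ring C benzyl unit. Ring B closes last, by oxidation at C1 and intramolecular enamine 1,6-addition.
Stereochemistry: C2 comes from an (R)-diphenylprolinol silyl ether catalyst and C1 from the trans-selective ring-closing transition state. Immediate hydride reduction of the C2 aldehyde secures (1S,2R).

Key step: step 9

Assumption: the facial bias of the catalyst in this ring closure is taken to match its intermolecular enamine additions, which points to the (R)-enantiomer for (2R); the (S)-enantiomer is equally available should the sense prove opposite.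

Step 1
Reactants: 1 vanillin (4-hydroxy-3-methoxybenzaldehyde)
Product: 2 4-(tert-butyldimethylsilyloxy)-3-methoxybenzaldehyde
Conditions: TBSCl, imidazole, CH2Cl2, 23 °C
Reagents that add atoms: tert-butyldimethylsilyl chloride, CC(C)(C)[Si](C)(C)Cl
Why: Imidazole-promoted silylation of a phenol is routine, and the aryl silyl ether masks the acidic OH during zinc insertion and cross-coupling yet later falls to buffered fluoride.

Step 2
Reactants: 2 4-(tert-butyldimethylsilyloxy)-3-methoxybenzaldehyde
Product: 3 [4-(tert-butyldimethylsilyloxy)-3-methoxyphenyl]methanol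
Conditions: NaBH4, MeOH, 0 °C
Reagents that add atoms: none
Why: Borohydride reduction of an aromatic aldehyde is fast at 0 °C, and the short, cold exposure leaves the aryl silyl ether intact.

Step 3
Reactants: 3 [4-(tert-butyldimethylsilyloxy)-3-methoxyphenyl]methanol
Product: 4 tert-butyl[4-(chloromethyl)-2-methoxyphenoxy]dimethylsilane
Conditions: MsCl, Et3N, CH2Cl2, 0 to 23 °C
Reagents that add atoms: methanesulfonyl chloride (chlorine source), CS(=O)(=O)Cl
Why: The mesylate of an electron-rich benzylic alcohol is displaced in situ by the liberated chloride, a standard entry to para-alkoxybenzyl chlorides under non-acidic conditions that spare the silyl ether.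

Step 4
Reactants: 5 2-bromo-4,5-dimethoxybenzaldehyde; 6 di-tert-butyl succinate
Product: 7 (E)-4-(2-bromo-4,5-dimethoxyphenyl)-3-(tert-butoxycarbonyl)but-3-enoic acid
Conditions: KOtBu, tBuOH, 50 °C; then aq. HCl
Reagents that add atoms: none
Why: In the Stobbe condensation the succinate enolate adds to the aldehyde, the aldolate closes to a paraconic ester and E1cB opening gives the half-ester; aromatic aldehydes give the (E)-isomer with ring A cis to the CH2CO2H arm, and matching base and ester excludes transesterification.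

Step 5
Reactants: 7 (E)-4-(2-bromo-4,5-dimethoxyphenyl)-3-(tert-butoxycarbonyl)but-3-enoic acid
Product: 8 tert-butyl (E)-3-(2-bromo-4,5-dimethoxyphenyl)-2-(2-hydroxyethyl)acrylate
Conditions: BH3·THF, THF, 0 to 23 °C
Reagents that add atoms: none
Why: Borane reduces the free acid through its acyloxyborane much faster than it touches the conjugated ester or the electron-poor trisubstituted alkene, and the bulky tert-butyl ester keeps the γ-hydroxy ester from lactonizing.

Step 6
Reactants: 4 tert-butyl[4-(chloromethyl)-2-methoxyphenoxy]dimethylsilane; 8 tert-butyl (E)-3-(2-bromo-4,5-dimethoxyphenyl)-2-(2-hydroxyethyl)acrylate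
Product: 10 tert-butyl (E)-3-{2-[4-(tert-butyldimethylsilyloxy)-3-methoxybenzyl]-4,5-dimethoxyphenyl}-2-(2-hydroxyethyl)acrylate, via benzylic zinc chloride 9 (not isolated)
Conditions: 4, Zn dust, LiCl, THF, 23 °C; then 8, Pd(OAc)2 (2 mol%), SPhos (4 mol%), THF, 23 to 40 °C
Reagents that add atoms: none
Why: In this Negishi coupling, LiCl-assisted zinc insertion is reliable for electron-rich benzylic chlorides, and zerovalent palladium bearing SPhos couples such reagents with hindered, electron-rich aryl bromides faster than a free hydroxyl group protonates them, so alcohol, ester and silyl ether persist.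

Step 7
Reactants: 10 tert-butyl (E)-3-{2-[4-(tert-butyldimethylsilyloxy)-3-methoxybenzyl]-4,5-dimethoxyphenyl}-2-(2-hydroxyethyl)acrylate
Product: 11 tert-butyl (E)-3-{2-[4-(tert-butyldimethylsilyloxy)-3-methoxybenzyl]-4,5-dimethoxyphenyl}-2-(2-oxoethyl)acrylate
Conditions: Dess–Martin periodinane, CH2Cl2, 0 °C
Reagents that add atoms: none
Why: Dess–Martin oxidation runs without base and is the usual way from a homoallylic alcohol to a β,γ-unsaturated aldehyde without moving the alkene.

Step 8
Reactants: 11 tert-butyl (E)-3-{2-[4-(tert-butyldimethylsilyloxy)-3-methoxybenzyl]-4,5-dimethoxyphenyl}-2-(2-oxoethyl)acrylate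
Product: 12 tert-butyl (E)-3-[2-(4-hydroxy-3-methoxybenzyl)-4,5-dimethoxyphenyl]-2-(2-oxoethyl)acrylate
Conditions: Bu4NF/AcOH (1:1), THF, 0 °C
Reagents that add atoms: none
Why: Fluoride cleaves aryl silyl ethers quickly because phenoxide leaves silicon readily, and the acetic acid buffer keeps the medium from enolizing the sensitive aldehyde.

Step 9
Reactants: 12 tert-butyl (E)-3-[2-(4-hydroxy-3-methoxybenzyl)-4,5-dimethoxyphenyl]-2-(2-oxoethyl)acrylate
Product: 15 tert-butyl (1S,2R)-2-formyl-1-(4-hydroxy-3-methoxyphenyl)-6,7-dimethoxy-1,2-dihydronaphthalene-3-carboxylate, via para-quinone methide 13 (not isolated), via dienamine 14 (not isolated)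
Conditions: Ag2O (1.5 equiv), 4 Å MS, CH2Cl2 (0.02 M), 23 °C, dark; filtration through Celite under Ar; then (R)-α,α-diphenylprolinol trimethylsilyl ether (20 mol%), PhCO2H (20 mol%), CH2Cl2, −20 °C
Reagents that add atoms: none
Why: Proposed new method: Ag2O (monovalent silver) takes two electrons and two protons from the phenol of ring C and its para C1H2 group to give quinone methide 13, which has no neighbouring sp3 C–H through which it could tautomerize, and filtration removes the oxidant before the amine or the product phenol can meet it. The aldehyde then condenses with the catalyst to dienamine 14, whose α-carbon C2 adds in 1,6-fashion to C1 so that ring C regains aromaticity as the phenol, and hydrolysis then returns the catalyst. The closest known reaction types are the intermolecular amine-catalysed α-alkylation of aldehydes by para-quinone methides and the cyclization of Ag2O-generated para-quinone methides onto tethered carbon nucleophiles; merging them into an intramolecular, enantioselective closure is the untested part. Ring B closes in a 6-(enolexo)-exo-trig mode, and because the (E)-alkene holds the C2 arm and ring A on the same side of C3=C4, only the six-membered ring is within reach and γ-attack through C4 is geometrically excluded. C2 is controlled by the diphenyl(trimethylsilyloxy)methyl group of the catalyst, which shields one face of the (E)-enamine, and C1 by a half-chair transition state that places the ring C unit and the enamine carbon anti and pseudoaxial, away from C8–H and from the bulky C3 ester, which gives the trans (1S,2R) product. The step needs oxidation of the phenol in preference to the aldehyde, which dry, neutral CH2Cl2 secures, and it tolerates alkene migration in 12 because the conjugated enal isomer would enter the same dienamine.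

Step 10
Reactants: 15 tert-butyl (1S,2R)-2-formyl-1-(4-hydroxy-3-methoxyphenyl)-6,7-dimethoxy-1,2-dihydronaphthalene-3-carboxylate
Product: 16 [(1S,2R)-1-(4-hydroxy-3-methoxyphenyl)-6,7-dimethoxy-1,2-dihydronaphthalene-2,3-diyl]dimethanol
Conditions: iBu2AlH (6 equiv), CH2Cl2, −78 to 0 °C
Reagents that add atoms: none
Why: Applied at once to crude 15, iBu2AlH reduces the aldehyde within minutes at −78 °C, which removes the only acidic C2–H before it can epimerize, and on warming it takes the conjugated ester in 1,2-fashion to the allylic alcohol.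

Step 11
Reactants: 16 [(1S,2R)-1-(4-hydroxy-3-methoxyphenyl)-6,7-dimethoxy-1,2-dihydronaphthalene-2,3-diyl]dimethanol
Product: 17 (1S,2R)-2-(hydroxymethyl)-1-(4-hydroxy-3-methoxyphenyl)-6,7-dimethoxy-1,2-dihydronaphthalene-3-carbaldehyde (CNP0485134.1)
Conditions: activated MnO2 (10 equiv), CH2Cl2, 23 °C, short contact time
Reagents that add atoms: none
Why: MnO2 oxidizes only the allylic, styrene-conjugated C3–CH2OH and leaves the saturated C2–CH2OH alone, a short contact time is meant to spare the phenol and ring B, and neither stereocentre is touched.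

Compound list
1 | vanillin | COc1cc(C=O)ccc1O | starting material
2 | 4-(tert-butyldimethylsilyloxy)-3-methoxybenzaldehyde | COc1cc(C=O)ccc1O[Si](C)(C)C(C)(C)C | intermediate
3 | [4-(tert-butyldimethylsilyloxy)-3-methoxyphenyl]methanol | COc1cc(CO)ccc1O[Si](C)(C)C(C)(C)C | intermediate
4 | tert-butyl[4-(chloromethyl)-2-methoxyphenoxy]dimethylsilane | COc1cc(CCl)ccc1O[Si](C)(C)C(C)(C)C | intermediate
5 | 2-bromo-4,5-dimethoxybenzaldehyde | COc1cc(Br)c(C=O)cc1OC | starting material
6 | di-tert-butyl succinate | CC(C)(C)OC(=O)CCC(=O)OC(C)(C)C | starting material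
7 | (E)-4-(2-bromo-4,5-dimethoxyphenyl)-3-(tert-butoxycarbonyl)but-3-enoic acid | COc1cc(Br)c(/C=C(\CC(=O)O)C(=O)OC(C)(C)C)cc1OC | intermediate
8 | tert-butyl (E)-3-(2-bromo-4,5-dimethoxyphenyl)-2-(2-hydroxyethyl)acrylate | COc1cc(Br)c(/C=C(\CCO)C(=O)OC(C)(C)C)cc1OC | intermediate
9 | [4-(tert-butyldimethylsilyloxy)-3-methoxybenzyl]zinc chloride (LiCl-solvated, not isolated) | COc1cc(C[Zn]Cl)ccc1O[Si](C)(C)C(C)(C)C | intermediate
10 | tert-butyl (E)-3-{2-[4-(tert-butyldimethylsilyloxy)-3-methoxybenzyl]-4,5-dimethoxyphenyl}-2-(2-hydroxyethyl)acrylate | COc1cc(Cc2cc(OC)c(OC)cc2/C=C(\CCO)C(=O)OC(C)(C)C)ccc1O[Si](C)(C)C(C)(C)C | intermediate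
11 | tert-butyl (E)-3-{2-[4-(tert-butyldimethylsilyloxy)-3-methoxybenzyl]-4,5-dimethoxyphenyl}-2-(2-oxoethyl)acrylate | COc1cc(Cc2cc(OC)c(OC)cc2/C=C(\CC=O)C(=O)OC(C)(C)C)ccc1O[Si](C)(C)C(C)(C)C | intermediate
12 | tert-butyl (E)-3-[2-(4-hydroxy-3-methoxybenzyl)-4,5-dimethoxyphenyl]-2-(2-oxoethyl)acrylate | COc1cc(Cc2cc(OC)c(OC)cc2/C=C(\CC=O)C(=O)OC(C)(C)C)ccc1O | intermediate
13 | para-quinone methide of 12: C1 is the exocyclic methylidene carbon of a 2-methoxycyclohexa-2,5-dien-1-one (exocyclic geometry undefined; not isolated) | COC1=CC(=Cc2cc(OC)c(OC)cc2/C=C(\CC=O)C(=O)OC(C)(C)C)C=CC1=O | intermediate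
14 | (E)-dienamine of 13 with (R)-α,α-diphenylprolinol trimethylsilyl ether (not isolated) | COC1=CC(=Cc2cc(OC)c(OC)cc2/C=C(\C=C\N3CCC[C@@H]3C(O[Si](C)(C)C)(c4ccccc4)c5ccccc5)C(=O)OC(C)(C)C)C=CC1=O | intermediate
15 | tert-butyl (1S,2R)-2-formyl-1-(4-hydroxy-3-methoxyphenyl)-6,7-dimethoxy-1,2-dihydronaphthalene-3-carboxylate (trans) | COc1cc([C@H]2c3cc(OC)c(OC)cc3C=C(C(=O)OC(C)(C)C)[C@@H]2C=O)ccc1O | intermediate
16 | [(1S,2R)-1-(4-hydroxy-3-methoxyphenyl)-6,7-dimethoxy-1,2-dihydronaphthalene-2,3-diyl]dimethanol | COc1cc([C@H]2c3cc(OC)c(OC)cc3C=C(CO)[C@@H]2CO)ccc1O | intermediate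
17 | (1S,2R)-2-(hydroxymethyl)-1-(4-hydroxy-3-methoxyphenyl)-6,7-dimethoxy-1,2-dihydronaphthalene-3-carbaldehyde | COc1cc([C@H]2c3cc(OC)c(OC)cc3C=C(C=O)[C@@H]2CO)ccc1O | target

Total step count: 11.
Longest linear sequence: 9 steps (1 → 2 → 3 → 4 → 10 → 11 → 12 → 15 → 16 → 17). The branch from 5 is 8 steps long.

Steps most likely to fail

1. Step 9 (new method).
Possible failure processes:
- sluggish C–C bond formation, because the ester-bearing dienamine is a weak nucleophile
- reversible capture of the amine at C1
- self-addition of the quinone methide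
- an uncatalysed racemic closure through the enol
- weak facial discrimination

The fallback uses known chemistry only, sets out from 6 and 2, and rejoins the route at 16. C1–C2 is made by an auxiliary-controlled aldol reaction, and ring B is closed instead at C1–C8a by Friedel–Crafts alkylation. Stobbe condensation of 6 with commercial 3,4-dimethoxybenzaldehyde (KOtBu, tBuOH) gives (E)-3-(tert-butoxycarbonyl)-4-(3,4-dimethoxyphenyl)but-3-enoic acid F1. Coupling with (S)-4-benzyl-2-oxazolidinone (PivCl, Et3N, LiCl, THF) gives the N-acyl oxazolidinone F2. Enolization with Bu2BOTf/iPr2NEt and addition to 2 at −78 °C gives the Evans syn-aldol adduct F3, in which the auxiliary fixes C2. BF3·OEt2 in CH2Cl2 at −40 °C ionizes the para-silyloxybenzylic alcohol, and ring A attacks para to its methoxy group to give the trans-dihydronaphthalene imide F4. LiBH4 (Et2O, MeOH, 0 °C) removes the auxiliary to give the silyl-protected hydroxy ester F5. iBu2AlH gives the silyl-protected diol F6, and Bu4NF releases 16.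

2. Step 11.
Possible failure processes:
- oxidation of the free phenol through C1–H, followed by aromatization of ring B
- further oxidation by way of the cyclic hemiacetal

The fallback sets out from 15 and rejoins at 17. In it the C3 carbon is never taken down to the alcohol, so no oxidant meets the phenol. NaBH4 (MeOH, −20 °C) converts 15 into the hydroxy ester F7. CF3CO2H in CH2Cl2 cleaves the tert-butyl ester and closes the fused α-alkylidene lactone F8. iBu2AlH (2.2 equiv, CH2Cl2, −78 °C) stops at the lactol F9. This is the ring tautomer of the hydroxy enal and should open to 17 on work-up.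

3. Step 6.
Possible failure processes:
- protonolysis of the zinc reagent by the hydroxyl group
- Wurtz-type homocoupling during zinc insertion
- slow oxidative addition to the hindered, electron-rich bromide

The fallback sets out from 8, uses 4, and rejoins at 10. The polarity of the coupling is reversed. Miyaura borylation of 8 (B2pin2, PdCl2(dppf), KOAc, dioxane, 80 °C) gives the aryl pinacol boronate F10. This is joined to benzylic chloride 4 by Suzuki–Miyaura coupling (Pd(OAc)2, SPhos, K3PO4, toluene/H2O, 60 °C), biphasic phosphate conditions being chosen to spare the aryl silyl ether.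

Further compounds
F1 | step 9 | (E)-3-(tert-butoxycarbonyl)-4-(3,4-dimethoxyphenyl)but-3-enoic acid | COc1ccc(/C=C(\CC(=O)O)C(=O)OC(C)(C)C)cc1OC
F2 | step 9 | tert-butyl (E)-2-{2-[(S)-4-benzyl-2-oxooxazolidin-3-yl]-2-oxoethyl}-3-(3,4-dimethoxyphenyl)acrylate | COc1ccc(/C=C(\CC(=O)N2[C@@H](Cc3ccccc3)COC2=O)C(=O)OC(C)(C)C)cc1OC
F3 | step 9 | Evans syn-aldol adduct of F2 with 2 (C2 S, carbinol carbon S) | COc1ccc(/C=C(\[C@@H]([C@H](O)c2ccc(O[Si](C)(C)C(C)(C)C)c(OC)c2)C(=O)N2[C@@H](Cc3ccccc3)COC2=O)C(=O)OC(C)(C)C)cc1OC
F4 | step 9 | tert-butyl (1S,2R)-2-[(S)-4-benzyl-2-oxooxazolidine-3-carbonyl]-1-[4-(tert-butyldimethylsilyloxy)-3-methoxyphenyl]-6,7-dimethoxy-1,2-dihydronaphthalene-3-carboxylate | COc1cc([C@H]2c3cc(OC)c(OC)cc3C=C(C(=O)OC(C)(C)C)[C@@H]2C(=O)N4[C@@H](Cc5ccccc5)COC4=O)ccc1O[Si](C)(C)C(C)(C)C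
F5 | step 9 | tert-butyl (1S,2R)-1-[4-(tert-butyldimethylsilyloxy)-3-methoxyphenyl]-2-(hydroxymethyl)-6,7-dimethoxy-1,2-dihydronaphthalene-3-carboxylate | COc1cc([C@H]2c3cc(OC)c(OC)cc3C=C(C(=O)OC(C)(C)C)[C@@H]2CO)ccc1O[Si](C)(C)C(C)(C)C
F6 | step 9 | {(1S,2R)-1-[4-(tert-butyldimethylsilyloxy)-3-methoxyphenyl]-6,7-dimethoxy-1,2-dihydronaphthalene-2,3-diyl}dimethanol | COc1cc([C@H]2c3cc(OC)c(OC)cc3C=C(CO)[C@@H]2CO)ccc1O[Si](C)(C)C(C)(C)C
F7 | step 11 | tert-butyl (1S,2R)-2-(hydroxymethyl)-1-(4-hydroxy-3-methoxyphenyl)-6,7-dimethoxy-1,2-dihydronaphthalene-3-carboxylate | COc1cc([C@H]2c3cc(OC)c(OC)cc3C=C(C(=O)OC(C)(C)C)[C@@H]2CO)ccc1O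
F8 | step 11 | (3aR,4S)-4-(4-hydroxy-3-methoxyphenyl)-6,7-dimethoxy-3a,4-dihydronaphtho[2,3-c]furan-1(3H)-one | COc1cc([C@H]2c3cc(OC)c(OC)cc3C=C4C(=O)OC[C@H]24)ccc1O
F9 | step 11 | (3aR,4S)-4-(4-hydroxy-3-methoxyphenyl)-6,7-dimethoxy-1,3,3a,4-tetrahydronaphtho[2,3-c]furan-1-ol (anomeric mixture) | COc1cc([C@H]2c3cc(OC)c(OC)cc3C=C4C(O)OC[C@H]24)ccc1O
F10 | step 6 | tert-butyl (E)-3-[4,5-dimethoxy-2-(4,4,5,5-tetramethyl-1,3,2-dioxaborolan-2-yl)phenyl]-2-(2-hydroxyethyl)acrylate | COc1cc(B2OC(C)(C)C(C)(C)O2)c(/C=C(\CCO)C(=O)OC(C)(C)C)cc1OC
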